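A direct plan would buy the ring as (R)-4-(tert-butyldimethylsilyloxy)cyclopent-2-enone A1, add an acetamide enolate to its ketone, grow the octenyl chain by Wittig reaction and then edit the ring to the silylated chloroenone A2.
It would join the upper chain by a lithium aldol reaction of A2 with the ynal A3 to give the propargylic aldol A4, then finish by Lindlar semihydrogenation, acetylation and desilylation.
Its weakest steps would be:
(a) the ring-editing detour to A2 (desilylation, directed epoxidation, oxidation, HCl opening, mesylation–elimination, resilylation): six operations that add one chlorine and move one double bond;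
(b) the late aldol union, which would set C7 and C8 in one event on the most advanced material, with facial control resting on the small difference between a silyloxy group and the octenyl chain at C12, and with a labile ynal;
(c) the semihydrogenation of A4, where a chloroenone and a second Z-alkene would have to survive hydrogen on palladium (over-reduction, loss of chlorine) on precious material.

**Plan of the new route**
The route cuts C9–C10 and C10=C11 (C10 and its chlorine arrive last, from a chloromethylphosphonate), C5=C6 (Wittig), C12–O and C12–C13 (lactone enolate chemistry) and C8–C12 (Fráter–Seebach alkylation).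
The enabling feature is that C6–C7–C8(–C9)–C12–C11 is an isocitric acid skeleton: O7 can lactonise onto C11 (γ-lactone, ring B: O7–C7–C8–C12–C11) with the C6 and C9 branches cis.
Ring B is made first and relays C7 (set by hydrogenation) to C8 and then to C12.
After reduction of C11, the cis C9 acid closes onto the lactol as a bicyclic acylal, in which C9 is an activated ester and C11 a stored aldehyde.
Ring A (C8–C9–C10–C11–C12) forms last, by acyl substitution at C9 and Horner–Wadsworth–Emmons closure onto C11.
No aldol union, no alkyne and no ring-oxygen shuffle occur; the chlorine comes in with C10 and both Z-alkenes are made on simple material.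

Key step: step 10

Remarks: atom numbers are the prostanoid numbers of the target (C1 ester carbon, C5=C6, C7 acetoxy carbon, C8–C12 ring, C13–C20 octenyl chain). Compounds 1, 3, 8, 15 and 20 are taken as purchased. In step 1 the (S)-ligand is assumed to give the (3R)-alcohol, as with 4-chloro- and 4-alkoxy-3-oxobutanoates; if the sense were reversed, the (R)-ligand would be used.

**Route**

Step 1
Reactants: 1 methyl 4,4-dimethoxy-3-oxobutanoate
Product: 2 methyl (3R)-3-hydroxy-4,4-dimethoxybutanoate
Conditions: H2 (50 atm), RuCl2[(S)-BINAP] (0.2 mol %), MeOH, 50 °C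
Reagents that add atoms: none
Why: Noyori asymmetric hydrogenation of a β-keto ester through the ruthenium–ester chelate should set C7, and the acetal carries C6 at the aldehyde level without a later oxidation.

Step 2
Reactants: 2 methyl (3R)-3-hydroxy-4,4-dimethoxybutanoate; 3 methyl bromoacetate
Product: 5 dimethyl (2S)-2-[(1R)-1-hydroxy-2,2-dimethoxyethyl]butanedioate, via dilithio dianion 4 (not isolated)
Conditions: LiN(iPr)2 (2.2 equiv), THF, −78 to −20 °C; 3, DMPU, −78 to −30 °C; aq NH4Cl
Reagents that add atoms: none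
Why: Fráter–Seebach alkylation: the lithium-chelated alkoxide–enolate should be alkylated on the face anti to the C6 substituent, which gives the 7,8-anti relationship of the target (C8 set from C7), and the dianion cannot lose its β-oxygen.

Step 3
Reactants: 5 dimethyl (2S)-2-[(1R)-1-hydroxy-2,2-dimethoxyethyl]butanedioate
Product: 7 (2R,3S)-2-(dimethoxymethyl)-5-oxooxolane-3-carboxylic acid (C6 acetal and C9 acid cis on ring B), via hydroxy diacid 6 (not isolated)
Conditions: LiOH (3 equiv), THF–H2O, 0 °C to rt; 1 M HCl to pH 2, EtOAc; then PhMe, 60 °C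
Reagents that add atoms: lithium hydroxide, [Li+].[OH-]
Why: Saponification and γ-lactonisation: only the C11 carboxyl can reach O7 through a five-membered ring, so ring B should close with the C9 acid left free, where as a carboxylate it shields C8–H in the enolate steps.

Step 4
Reactants: 8 (Z)-oct-2-en-1-ol
Product: 9 (Z)-1-bromooct-2-ene
Conditions: CBr4, PPh3, CH2Cl2, 0 °C
Reagents that add atoms: tetrabromomethane, BrC(Br)(Br)Br
Why: Appel bromination of a primary allylic alcohol is an SN2 displacement at low temperature and should leave the Z-alkene unchanged.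

Step 5
Reactants: 7 (2R,3S)-2-(dimethoxymethyl)-5-oxooxolane-3-carboxylic acid; 9 (Z)-1-bromooct-2-ene
Product: 11 (2R,3S,4S)-2-(dimethoxymethyl)-4-[(2Z)-oct-2-en-1-yl]-5-oxooxolane-3-carboxylic acid, via dilithio dianion 10 (not isolated)
Conditions: LiN(SiMe3)2 (2.2 equiv), THF–DMPU, −78 °C; 9, −78 to −40 °C; aq citric acid
Reagents that add atoms: none
Why: Alkylation of a paraconic-acid-type dianion: the carboxylate keeps C8–H from being removed, so only the lactone α-carbon C12 is enolised, and SN2 attack on the primary allylic bromide should bring in the (Z)-octenyl chain anti to the C9 carboxylate (this C12 configuration is erased in step 6).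

Step 6
Reactants: 11 (2R,3S,4S)-2-(dimethoxymethyl)-4-[(2Z)-oct-2-en-1-yl]-5-oxooxolane-3-carboxylic acid
Product: 13 (2R,3R,4S)-2-(dimethoxymethyl)-4-hydroxy-4-[(2Z)-oct-2-en-1-yl]-5-oxooxolane-3-carboxylic acid, via dipotassium dianion 12 (not isolated)
Conditions: KN(SiMe3)2 (2.3 equiv), THF, −78 °C; 3-phenyl-2-(phenylsulfonyl)oxaziridine, −78 °C; aq NH4Cl
Reagents that add atoms: 3-phenyl-2-(phenylsulfonyl)oxaziridine, O=S(=O)(c1ccccc1)N1OC1c1ccccc1
Why: Davis enolate hydroxylation: the planar C12 enolate of ring B should be oxidised from the face opposite the two cis substituents at C7 and C8, so the hydroxyl ends trans to the C9 carboxyl and the octenyl chain cis to it, which is the C8/C12 relationship of the target (C12 set from C8).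

Step 7
Reactants: 13 (2R,3R,4S)-2-(dimethoxymethyl)-4-hydroxy-4-[(2Z)-oct-2-en-1-yl]-5-oxooxolane-3-carboxylic acid
Product: 14 (2R,3R,4S)-2-formyl-4-hydroxy-4-[(2Z)-oct-2-en-1-yl]-5-oxooxolane-3-carboxylic acid (drawn open; expected to sit largely as the cyclic pseudo-acid with the cis C9 carboxyl)
Conditions: CF3CO2H–H2O (9:1), 0 °C to rt
Reagents that add atoms: water, O
Why: Acid hydrolysis of the dimethyl acetal should free the C6 aldehyde, while the lactone and the tertiary alcohol are stable to aqueous acid.

Step 8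
Reactants: 14 (2R,3R,4S)-2-formyl-4-hydroxy-4-[(2Z)-oct-2-en-1-yl]-5-oxooxolane-3-carboxylic acid; 15 (4-carboxybutyl)triphenylphosphonium bromide
Product: 17 (2S,3R,4S)-2-[(1Z)-5-carboxypent-1-en-1-yl]-4-hydroxy-4-[(2Z)-oct-2-en-1-yl]-5-oxooxolane-3-carboxylic acid, via ylide carboxylate 16 (not isolated)
Conditions: 15 (3.5 equiv), NaN(SiMe3)2 (7 equiv), THF, 0 °C; 14, −78 to 0 °C; aq citric acid
Reagents that add atoms: none
Why: Lithium-free Wittig olefination with a non-stabilised ylide is under kinetic control and should give the 5Z-alkene; the aldehyde reacts at −78 °C, far faster than the lactone, and C1 arrives as an inert carboxylate.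

Step 9
Reactants: 17 (2S,3R,4S)-2-[(1Z)-5-carboxypent-1-en-1-yl]-4-hydroxy-4-[(2Z)-oct-2-en-1-yl]-5-oxooxolane-3-carboxylic acid
Product: 19 (5Z)-6-[(1R,4R,5S,7S)-7-hydroxy-7-[(2Z)-oct-2-en-1-yl]-3-oxo-2,6-dioxabicyclo[2.2.1]heptan-5-yl]hex-5-enoic acid (the C9 carboxyl lactonised onto the lactol carbon C11), via lactol diacid 18 (not isolated)
Conditions: LiN(SiMe3)2 (3.0 equiv), THF, −78 °C; iBu2AlH (1.3 equiv), −78 to −40 °C; aq potassium sodium tartrate, then pH 3; PPTS (10 mol %), 4 Å sieves, CH2Cl2 (0.005 M), rt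
Reagents that add atoms: none
Why: Half-reduction of the lactone (the three acidic sites are held as lithium salts, which the hydride should not reduce at low temperature) followed by acid-catalysed dehydrative acylal formation: only the cis C9 carboxyl can reach C11, so C9 is told apart from the C1 acid and activated, and C11 is stored at the aldehyde level.

Step 10
Reactants: 19 (5Z)-6-[(1R,4R,5S,7S)-7-hydroxy-7-[(2Z)-oct-2-en-1-yl]-3-oxo-2,6-dioxabicyclo[2.2.1]heptan-5-yl]hex-5-enoic acid; 20 diethyl (chloromethyl)phosphonate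
Product: 23 (5Z,7S)-7-[(1R,2S)-4-chloro-2-hydroxy-2-[(2Z)-oct-2-en-1-yl]-5-oxocyclopent-3-en-1-yl]-7-hydroxyhept-5-enoic acid, via lithiated phosphonate 21 (not isolated), via ketophosphonate lactol 22 (not isolated)
Conditions: 19, LiN(SiMe3)2 (2.0 equiv), THF, −78 °C; 21 (from 20 and LiN(iPr)2, 2.3 equiv), −78 to −20 °C; AcOH; then LiCl, iPr2NEt, MeCN, 0 °C to rt
Reagents that add atoms: none
Why: The carbanion 21 should add to the strained acylal carbonyl C9 and the adduct collapse with loss of the C11 lactol oxide to give the α-chloro-β-ketophosphonate 22, after which, under Masamune–Roush conditions, C10 adds to the ring-opened C11 aldehyde and the oxaphosphetane breaks down to the C10=C11 alkene and diethyl phosphate. The closest known reaction types are the conversion of lactones and enol lactones into cycloalkenones with lithiated methylphosphonates (acylation, then intramolecular Horner–Wadsworth–Emmons reaction) and the olefination of aldehydes with α-chloro phosphonates, which keeps the chlorine on the new alkene. Ring A closes by attack of C10 on the C11 carbonyl, a 5-(enolendo)-exo-trig addition that is routine for ketophosphonate and 1,4-dicarbonyl cyclisations, and the five-membered ring can hold only the cis chloroalkene. No stereocentre is formed: C7, C8 and C12 come from steps 1, 2 and 6, C8–H is a bridgehead proton in 19 and cannot be enolised during the acylation, and in 22 the C10–H between carbonyl, phosphoryl and chlorine is removed long before C8–H. The step needs attack at C9 and not C1 (C1 is an inert carboxylate) and olefination instead of Darzens closure (favoured by the β-keto phosphonate), and it frees the C7 hydroxyl as ring B opens.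

Step 11
Reactants: 23 (5Z,7S)-7-[(1R,2S)-4-chloro-2-hydroxy-2-[(2Z)-oct-2-en-1-yl]-5-oxocyclopent-3-en-1-yl]-7-hydroxyhept-5-enoic acid
Product: 24 methyl (5Z,7S)-7-[(1R,2S)-4-chloro-2-hydroxy-2-[(2Z)-oct-2-en-1-yl]-5-oxocyclopent-3-en-1-yl]-7-hydroxyhept-5-enoate
Conditions: Me3SiCHN2 (1.1 equiv), PhMe–MeOH (4:1), 0 °C
Reagents that add atoms: (trimethylsilyl)diazomethane, C[Si](C)(C)C=[N+]=[N-]
Why: O-methylation of the only carboxylic acid by a diazoalkane under neutral conditions should leave the β-hydroxy ketone, the chloroenone and both Z-alkenes alone.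

Step 12
Reactants: 24 methyl (5Z,7S)-7-[(1R,2S)-4-chloro-2-hydroxy-2-[(2Z)-oct-2-en-1-yl]-5-oxocyclopent-3-en-1-yl]-7-hydroxyhept-5-enoate
Product: 25 punaglandin 8, methyl (5Z,7S)-7-acetoxy-7-[(1R,2S)-4-chloro-2-hydroxy-2-[(2Z)-oct-2-en-1-yl]-5-oxocyclopent-3-en-1-yl]hept-5-enoate
Conditions: Ac2O, pyridine, CH2Cl2, 0 °C to rt
Reagents that add atoms: acetic anhydride, CC(=O)OC(C)=O
Why: O-acetylation of the secondary C7 hydroxyl with retention; the hindered tertiary C12 hydroxyl should not react without an acyl-transfer catalyst, and pyridine is too weak to start β-elimination of the acetate.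

**Compound list**
1 | methyl 4,4-dimethoxy-3-oxobutanoate | COC(=O)CC(=O)C(OC)OC | starting material
2 | methyl (3R)-3-hydroxy-4,4-dimethoxybutanoate | COC(=O)C[C@@H](O)C(OC)OC | intermediate
3 | methyl bromoacetate | COC(=O)CBr | starting material
4 | dilithio dianion of 2 (lithium alkoxide, lithium ester enolate) | COC(O[Li])=C[C@@H](O[Li])C(OC)OC | intermediate (not isolated)
5 | dimethyl (2S)-2-[(1R)-1-hydroxy-2,2-dimethoxyethyl]butanedioate | COC(=O)C[C@H](C(=O)OC)[C@@H](O)C(OC)OC | intermediate
6 | (2S)-2-[(1R)-1-hydroxy-2,2-dimethoxyethyl]butanedioic acid | OC(=O)C[C@H](C(=O)O)[C@@H](O)C(OC)OC | intermediate (not isolated)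
7 | (2R,3S)-2-(dimethoxymethyl)-5-oxooxolane-3-carboxylic acid | C1C(=O)O[C@@H](C(OC)OC)[C@H]1C(=O)O | intermediate
8 | (Z)-oct-2-en-1-ol | CCCCC/C=C\CO | starting material
9 | (Z)-1-bromooct-2-ene | CCCCC/C=C\CBr | intermediate
10 | dilithio dianion of 7 (lithium carboxylate, lithium lactone enolate) | C1=C(O[Li])O[C@@H](C(OC)OC)[C@H]1C(=O)O[Li] | intermediate (not isolated)
11 | (2R,3S,4S)-2-(dimethoxymethyl)-4-[(2Z)-oct-2-en-1-yl]-5-oxooxolane-3-carboxylic acid | CCCCC/C=C\C[C@@H]1C(=O)O[C@@H](C(OC)OC)[C@H]1C(=O)O | intermediate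
12 | dipotassium dianion of 11 (potassium carboxylate, potassium lactone enolate) | CCCCC/C=C\CC1=C(O[K])O[C@@H](C(OC)OC)[C@H]1C(=O)O[K] | intermediate (not isolated)
13 | (2R,3R,4S)-2-(dimethoxymethyl)-4-hydroxy-4-[(2Z)-oct-2-en-1-yl]-5-oxooxolane-3-carboxylic acid | CCCCC/C=C\C[C@@]1(O)C(=O)O[C@@H](C(OC)OC)[C@H]1C(=O)O | intermediate
14 | (2R,3R,4S)-2-formyl-4-hydroxy-4-[(2Z)-oct-2-en-1-yl]-5-oxooxolane-3-carboxylic acid | CCCCC/C=C\C[C@@]1(O)C(=O)O[C@@H](C=O)[C@H]1C(=O)O | intermediate
15 | (4-carboxybutyl)triphenylphosphonium bromide | OC(=O)CCCC[P+](c1ccccc1)(c1ccccc1)c1ccccc1.[Br-] | starting material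
16 | sodium 5-(triphenyl-λ5-phosphanylidene)pentanoate | [Na+].[O-]C(=O)CCCC=P(c1ccccc1)(c1ccccc1)c1ccccc1 | intermediate (not isolated)
17 | (2S,3R,4S)-2-[(1Z)-5-carboxypent-1-en-1-yl]-4-hydroxy-4-[(2Z)-oct-2-en-1-yl]-5-oxooxolane-3-carboxylic acid | CCCCC/C=C\C[C@@]1(O)C(=O)O[C@@H](/C=C\CCCC(=O)O)[C@H]1C(=O)O | intermediate
18 | (2S,3R,4S)-2-[(1Z)-5-carboxypent-1-en-1-yl]-4,5-dihydroxy-4-[(2Z)-oct-2-en-1-yl]oxolane-3-carboxylic acid (C5 anomers) | CCCCC/C=C\C[C@@]1(O)C(O)O[C@@H](/C=C\CCCC(=O)O)[C@H]1C(=O)O | intermediate (not isolated)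
19 | (5Z)-6-[(1R,4R,5S,7S)-7-hydroxy-7-[(2Z)-oct-2-en-1-yl]-3-oxo-2,6-dioxabicyclo[2.2.1]heptan-5-yl]hex-5-enoic acid | CCCCC/C=C\C[C@@]1(O)[C@@H]2O[C@@H](/C=C\CCCC(=O)O)[C@H]1C(=O)O2 | intermediate
20 | diethyl (chloromethyl)phosphonate | CCOP(=O)(CCl)OCC | starting material
21 | diethyl [chloro(lithio)methyl]phosphonate | CCOP(=O)(C([Li])Cl)OCC | intermediate (not isolated)
22 | (5Z)-6-[(2S,3R,4S)-3-[chloro(diethoxyphosphoryl)acetyl]-4,5-dihydroxy-4-[(2Z)-oct-2-en-1-yl]oxolan-2-yl]hex-5-enoic acid (mixture at C5 and at the chlorinated carbon) | CCCCC/C=C\C[C@@]1(O)C(O)O[C@@H](/C=C\CCCC(=O)O)[C@H]1C(=O)C(Cl)P(=O)(OCC)OCC | intermediate (not isolated)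
23 | (5Z,7S)-7-[(1R,2S)-4-chloro-2-hydroxy-2-[(2Z)-oct-2-en-1-yl]-5-oxocyclopent-3-en-1-yl]-7-hydroxyhept-5-enoic acid | CCCCC/C=C\C[C@@]1(O)C=C(Cl)C(=O)[C@@H]1[C@H](/C=C\CCCC(=O)O)O | intermediate
24 | methyl (5Z,7S)-7-[(1R,2S)-4-chloro-2-hydroxy-2-[(2Z)-oct-2-en-1-yl]-5-oxocyclopent-3-en-1-yl]-7-hydroxyhept-5-enoate | CCCCC/C=C\C[C@@]1(O)C=C(Cl)C(=O)[C@@H]1[C@H](/C=C\CCCC(=O)OC)O | intermediate
25 | punaglandin 8 | CCCCC/C=C\C[C@@]1(O)C=C(Cl)C(=O)[C@@H]1[C@H](/C=C\CCCC(=O)OC)OC(C)=O | target

**Step count and risks**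
Total steps: 12. Longest linear sequence: 11 (steps 1–3 and 5–12; step 4 is a one-step side branch).

Step 10 is the most likely to fail. The acylal carbonyl of 19 is shielded on both faces (by the octenyl chain on the one-carbon bridge and by the alkenyl chain on the neighbouring bridge carbon), so addition of the bulky phosphonate carbanion may be slower than its decay; epoxide (Darzens) closure could also compete with olefination. A fallback with another bond-forming logic would set out from 19. Dichloromethyllithium F1 (CH2Cl2, LiN(iPr)2, THF, −100 °C), a small and very reactive carbanion, would add to the acylal carbonyl and give, after collapse and AcOH quench, the dichloromethyl ketone lactol F2. Et3N with MgBr2·OEt2 would close ring A by intramolecular aldol addition to the 2,2-dichloro-3-hydroxycyclopentanone F3. CrCl2 in THF would then remove one chlorine and the C11 hydroxyl by reductive β-elimination, the usual way from α,α-dichloro-β-hydroxy carbonyl compounds to α-chloroenones, and the route would be rejoined at 23.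

Step 9 is the second risk. The lactol may be over-reduced, or the strained bicyclic acylal may close reluctantly under equilibrating acid catalysis, with the lactol acid resting as other ring-chain tautomers or oligomerising. The fallback would set out from 17 and close the ring under kinetic control by glycosyl-ester chemistry. After the same reduction to 18, Ac2O–pyridine would give the anomeric acetate F4 (mixed anhydrides of the acids revert on aqueous work-up). BF3·OEt2 at −40 °C would ionise F4 to the C11 oxocarbenium ion, which the cis C9 carboxylic acid would capture, and the route would be rejoined at 19.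

Step 6 is the third risk. Enolisation of C12–H may be slow or incomplete, because this proton lies on the face of the two cis substituents, and oxidation could then be poor or occur on the wrong face. The fallback would set out from 7 and needs no enolate of the substituted lactone. LiN(SiMe3)2 and CH2=NMe2+ I− would give the Mannich base F5, and MeI then NaHCO3 the α-methylene lactone F6. Dimethyldioxirane would epoxidise the exocyclic alkene from the open face to the spiro-epoxide F7, which already holds the C12–O bond on the required side. (Z)-Hept-1-enylcopper F9, made from pentylcopper F8 (C5H11MgBr, CuBr·SMe2) by carbocupration of acetylene, would open the epoxide at its CH2 terminus with BF3·OEt2, and the route would be rejoined at 13.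

**Further compounds**
F1 | step 10 | dichloromethyllithium | [Li]C(Cl)Cl
F2 | step 10 | (5Z)-6-[(2S,3R,4S)-3-(dichloroacetyl)-4,5-dihydroxy-4-[(2Z)-oct-2-en-1-yl]oxolan-2-yl]hex-5-enoic acid (C5 anomers) | CCCCC/C=C\C[C@@]1(O)C(O)O[C@@H](/C=C\CCCC(=O)O)[C@H]1C(=O)C(Cl)Cl
F3 | step 10 | (5Z,7S)-7-[(1R,2S)-4,4-dichloro-2,3-dihydroxy-2-[(2Z)-oct-2-en-1-yl]-5-oxocyclopentyl]-7-hydroxyhept-5-enoic acid (C3 epimers) | CCCCC/C=C\C[C@@]1(O)C(O)C(Cl)(Cl)C(=O)[C@@H]1[C@H](/C=C\CCCC(=O)O)O
F4 | step 9 | (2S,3R,4S)-5-acetoxy-2-[(1Z)-5-carboxypent-1-en-1-yl]-4-hydroxy-4-[(2Z)-oct-2-en-1-yl]oxolane-3-carboxylic acid (C5 anomers) | CCCCC/C=C\C[C@@]1(O)C(OC(C)=O)O[C@@H](/C=C\CCCC(=O)O)[C@H]1C(=O)O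
F5 | step 6 | (2R,3S)-2-(dimethoxymethyl)-4-[(dimethylamino)methyl]-5-oxooxolane-3-carboxylic acid (C4 epimers) | CN(C)CC1C(=O)O[C@@H](C(OC)OC)[C@H]1C(=O)O
F6 | step 6 | (2R,3S)-2-(dimethoxymethyl)-4-methylidene-5-oxooxolane-3-carboxylic acid | C=C1C(=O)O[C@@H](C(OC)OC)[C@H]1C(=O)O
F7 | step 6 | 6-(dimethoxymethyl)-4-oxo-1,5-dioxaspiro[2.4]heptane-7-carboxylic acid, epoxide oxygen on the face opposite the cis acetal and carboxyl groups | C1[C@@]2(O1)C(=O)O[C@@H](C(OC)OC)[C@H]2C(=O)O
F8 | step 6 | pentylcopper | CCCCC[Cu]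
F9 | step 6 | (Z)-hept-1-en-1-ylcopper | CCCCC/C=C\[Cu]
A1 | direct plan | (R)-4-(tert-butyldimethylsilyloxy)cyclopent-2-en-1-one | O=C1C=C[C@H](O[Si](C)(C)C(C)(C)C)C1
A2 | direct plan | (4S)-2-chloro-4-[(Z)-oct-2-en-1-yl]-4-(triethylsilyloxy)cyclopent-2-en-1-one | CCCCC/C=C\C[C@@]1(O[Si](CC)(CC)CC)C=C(Cl)C(=O)C1
A3 | direct plan | methyl 7-oxohept-5-ynoate | COC(=O)CCCC#CC=O
A4 | direct plan | methyl (7R)-7-[(1R,2S)-4-chloro-2-[(Z)-oct-2-en-1-yl]-5-oxo-2-(triethylsilyloxy)cyclopent-3-en-1-yl]-7-hydroxyhept-5-ynoate | CCCCC/C=C\C[C@@]1(O[Si](CC)(CC)CC)C=C(Cl)C(=O)[C@@H]1[C@H](C#CCCCC(=O)OC)O
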